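**Retrosynthetic overview**

- The pyrroline is closed last: acid unmasks a secondary amine that cyclodehydrates onto a C3 ketone; the C2–C3 bond comes from coupling a primary iodide on the azepane core with a thioester of (2S,4S)-4-methyl-5-oxooxolane-2-carboxylic acid (from the L-glutamic-acid-derived lactone acid).
- The spiro hydroxy-lactone comes from anti C13-methylation of a β-hydroxy-lactone dianion, preceded by face-selective hydrogenation of a spiro tetronic acid, itself made by annulating a β-lithio-β-benzyloxyacrylate onto the C11 lactone.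
- The C11 lactone comes from conjugate reduction of a butenolide, which is formed by an intramolecular oxazole–alkyne Diels–Alder/retro-Diels–Alder reaction (C8–C9 and C10–C11 bonds, loss of MeCN).
- The cycloaddition substrate is assembled from N-Boc-L-homoserine lactone (C9a), 2-(3-bromopropyl)-5-methoxy-4-methyloxazole and EtI.
- Ring order: azepane + furan (one cycloaddition) → γ-lactone → spiro lactone → side-chain lactone (attached preformed) → pyrroline.

Assumption: locants in the comments follow the usual Stemona numbering of the target (azepane N4–C5–C6–C7–C8(O)–C9–C9a; pyrroline C1–C3; C10 bears ethyl; C11 spiro; C12 CHOH; C13 CHMe; C14 lactone C=O; C18–C21 side lactone), and compounds 1, 4, 14 and 22 are taken as catalogue chemicals.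

**Route**

Step 1
Reactants: 1 DL-alanine methyl ester hydrochloride
Product: 2 methyl N-(4-bromobutanoyl)-DL-alaninate
Conditions: 4-bromobutanoyl chloride, Et3N (2.2 equiv), CH2Cl2, 0 °C → rt
Reagents that add atoms: 4-bromobutanoyl chloride O=C(Cl)CCCBr
Why: Simple N-acylation of the amine; the racemic centre does not matter because it becomes the sp2 C4 of the oxazole.

Step 2
Reactants: 2 methyl N-(4-bromobutanoyl)-DL-alaninate
Product: 3 2-(3-bromopropyl)-5-methoxy-4-methyl-1,3-oxazole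
Conditions: P2O5, CHCl3, 60 °C
Reagents that add atoms: none
Why: Robinson–Gabriel-type cyclodehydration of an N-acyl amino ester gives the 5-alkoxyoxazole that serves as the azadiene in step 7.

Step 3
Reactants: 4 tert-butyl N-[(3S)-2-oxooxolan-3-yl]carbamate (N-Boc-L-homoserine lactone)
Product: 6 tert-butyl N-[(3S)-5-hydroxypent-1-yn-3-yl]carbamate, via lactol 5 (not isolated)
Conditions: iBu2AlH (2.2 equiv), CH2Cl2, −78 °C; then MeOH, K2CO3, dimethyl (1-diazo-2-oxopropyl)phosphonate, 0 °C → rt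
Reagents that add atoms: dimethyl (1-diazo-2-oxopropyl)phosphonate CC(=O)C(=[N+]=[N-])P(=O)(OC)OC
Why: Half-reduction of the lactone followed by Seyferth–Gilbert homologation with the Ohira–Bestmann reagent turns the carbonyl into a terminal alkyne under mild carbonate conditions that leave the purchased (S)-centre (future C9a) untouched.

Step 4
Reactants: 6 tert-butyl N-[(3S)-5-hydroxypent-1-yn-3-yl]carbamate
Product: 7 tert-butyl N-[(3S)-5-(benzyloxy)pent-1-yn-3-yl]carbamate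
Conditions: benzyl 2,2,2-trichloroacetimidate, TfOH (5 mol %), CH2Cl2–cyclohexane, 0 °C
Reagents that add atoms: benzyl 2,2,2-trichloroacetimidate ClC(Cl)(Cl)C(=N)OCc1ccccc1
Why: Acid-catalysed imidate O-benzylation protects the primary alcohol without base, so neither the carbamate N–H nor the alkyne C–H reacts.

Step 5
Reactants: 7 tert-butyl N-[(3S)-5-(benzyloxy)pent-1-yn-3-yl]carbamate; 3 2-(3-bromopropyl)-5-methoxy-4-methyl-1,3-oxazole
Product: 8 tert-butyl N-[(3S)-5-(benzyloxy)pent-1-yn-3-yl]-N-[3-(5-methoxy-4-methyl-1,3-oxazol-2-yl)propyl]carbamate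
Conditions: NaH (1.05 equiv), DMF, 0 °C; then 3, rt
Reagents that add atoms: none
Why: The carbamate N–H is the most acidic site, so its sodium salt undergoes clean N-alkylation with the primary bromide and installs the three-carbon tether C5–C7.

Step 6
Reactants: 8 tert-butyl N-[(3S)-5-(benzyloxy)pent-1-yn-3-yl]-N-[3-(5-methoxy-4-methyl-1,3-oxazol-2-yl)propyl]carbamate
Product: 9 tert-butyl N-[(3S)-1-(benzyloxy)hept-4-yn-3-yl]-N-[3-(5-methoxy-4-methyl-1,3-oxazol-2-yl)propyl]carbamate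
Conditions: n-BuLi (1.05 equiv), THF, −78 °C; EtI, DMPU, −78 °C → rt
Reagents that add atoms: iodoethane CCI
Why: Alkylation of the lithium acetylide places the future C10 ethyl group on the alkyne.

Step 7
Reactants: 9 tert-butyl N-[(3S)-1-(benzyloxy)hept-4-yn-3-yl]-N-[3-(5-methoxy-4-methyl-1,3-oxazol-2-yl)propyl]carbamate
Product: 12 tert-butyl (4S,8aR)-4-[2-(benzyloxy)ethyl]-3-ethyl-2-oxo-2,4,6,7,8,8a-hexahydro-5H-furo[3,2-c]azepine-5-carboxylate, via cycloadduct 10 (not isolated), via methoxyfuran 11 (not isolated)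
Conditions: o-dichlorobenzene, 150 °C; then PPTS (cat.), THF–H2O, rt; then Et3N (cat.), rt
Reagents that add atoms: water O
Why: Intramolecular oxazole–alkyne Diels–Alder reaction closes the azepane, retro-Diels–Alder loss of acetonitrile gives the 2-methoxyfuran, and mild hydrolysis protonates C8 to the conjugated butenolide, whose exchangeable γ-proton is expected to let C8 settle with H8 on the face of the C9a side chain.

Step 8
Reactants: 12 tert-butyl (4S,8aR)-4-[2-(benzyloxy)ethyl]-3-ethyl-2-oxo-2,4,6,7,8,8a-hexahydro-5H-furo[3,2-c]azepine-5-carboxylate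
Product: 13 tert-butyl (3S,3aR,4S,8aR)-4-[2-(benzyloxy)ethyl]-3-ethyl-2-oxooctahydro-5H-furo[3,2-c]azepine-5-carboxylate
Conditions: NaBH4, NiCl2·6H2O (0.3 equiv), MeOH, −30 → 0 °C
Reagents that add atoms: none
Why: Nickel boride conjugate reduction delivers hydrogen to C9 anti to the C9a side chain (H9 cis to H9a, trans-fused lactone), and the basic medium equilibrates C10 so that ethyl ends trans to the C9–C9a bond.

Step 9
Reactants: 14 methyl prop-2-ynoate
Product: 15 methyl (2E)-3-(benzyloxy)prop-2-enoate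
Conditions: BnOH, DABCO (10 mol %), CH2Cl2, rt
Reagents that add atoms: benzyl alcohol OCc1ccccc1
Why: Amine-catalysed oxa-Michael addition to the propiolate gives the (E)-β-alkoxyacrylate.

Step 10
Reactants: 13 tert-butyl (3S,3aR,4S,8aR)-4-[2-(benzyloxy)ethyl]-3-ethyl-2-oxooctahydro-5H-furo[3,2-c]azepine-5-carboxylate; 15 methyl (2E)-3-(benzyloxy)prop-2-enoate
Product: 17 tert-butyl (2R,3S,3aR,4S,8aR)-3'-(benzyloxy)-4-[2-(benzyloxy)ethyl]-3-ethyl-5'-oxooctahydro-5'H-spiro[furo[3,2-c]azepine-2,2'-furan]-5-carboxylate, via hemiketal ester 16 (not isolated)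
Conditions: 15 (2.5 equiv), LiN(iPr)2 (2.5 equiv), THF, −90 °C; add 13, −90 → −20 °C; AcOH
Reagents that add atoms: none
Why: Tetronate annulation: the chelated β-lithio-β-alkoxyacrylate adds to the lactone carbonyl anti to the C10 ethyl group and the hemiketal alkoxide lactonises onto the cis ester, so C11 is set with the lactone oxygen syn to ethyl (11R).

Step 11
Reactants: 17 tert-butyl (2R,3S,3aR,4S,8aR)-3'-(benzyloxy)-4-[2-(benzyloxy)ethyl]-3-ethyl-5'-oxooctahydro-5'H-spiro[furo[3,2-c]azepine-2,2'-furan]-5-carboxylate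
Product: 19 tert-butyl (2R,3S,3aR,3'R,4S,8aR)-3-ethyl-3'-hydroxy-4-(2-hydroxyethyl)-5'-oxooctahydrospiro[furo[3,2-c]azepine-2,2'-oxolane]-5-carboxylate, via tetronic acid 18 (not isolated)
Conditions: H2 (1 atm), Pd/C, EtOAc, rt; then Rh/Al2O3, H2 (5 bar), EtOAc–AcOH, rt
Reagents that add atoms: none
Why: Hydrogenolysis of both benzyl ethers, then syn hydrogenation of the tetronic acid enol on rhodium from the open face next to the ring oxygen O14, places the C12 hydroxyl on the C10 side (12R).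

Step 12
Reactants: 19 tert-butyl (2R,3S,3aR,3'R,4S,8aR)-3-ethyl-3'-hydroxy-4-(2-hydroxyethyl)-5'-oxooctahydrospiro[furo[3,2-c]azepine-2,2'-oxolane]-5-carboxylate
Product: 20 tert-butyl (2R,3S,3aR,3'R,4S,4'R,8aR)-3-ethyl-3'-hydroxy-4-(2-hydroxyethyl)-4'-methyl-5'-oxooctahydrospiro[furo[3,2-c]azepine-2,2'-oxolane]-5-carboxylate
Conditions: LiN(iPr)2 (3.5 equiv), THF–DMPU, −78 → −40 °C; MeI (1.3 equiv), −78 °C
Reagents that add atoms: iodomethane CI
Why: Fráter–Seebach alkylation: the alkoxide–enolate of the β-hydroxy lactone is methylated anti to the C12 alkoxide, giving the trans 12-OH/13-Me pair (13R), while the lithium alkoxides do not react with MeI at this temperature.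

Step 13
Reactants: 20 tert-butyl (2R,3S,3aR,3'R,4S,4'R,8aR)-3-ethyl-3'-hydroxy-4-(2-hydroxyethyl)-4'-methyl-5'-oxooctahydrospiro[furo[3,2-c]azepine-2,2'-oxolane]-5-carboxylate
Product: 21 tert-butyl (2R,3S,3aR,3'R,4S,4'R,8aR)-3-ethyl-3'-hydroxy-4-(2-iodoethyl)-4'-methyl-5'-oxooctahydrospiro[furo[3,2-c]azepine-2,2'-oxolane]-5-carboxylate
Conditions: I2, PPh3, imidazole, CH2Cl2, 0 °C
Reagents that add atoms: iodine [I][I]
Why: Appel-type iodination is selective for the primary alcohol over the hindered secondary hydroxyl next to the spiro centre.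

Step 14
Reactants: 22 (2S)-5-oxooxolane-2-carboxylic acid
Product: 23 benzyl (2S)-5-oxooxolane-2-carboxylate
Conditions: BnBr, KHCO3, DMF, rt
Reagents that add atoms: benzyl bromide BrCc1ccccc1
Why: Carboxylate O-alkylation under weakly basic conditions keeps the purchased C2 centre (future C18).

Step 15
Reactants: 23 benzyl (2S)-5-oxooxolane-2-carboxylate
Product: 24 benzyl (2S,4E)-4-[(dimethylamino)methylidene]-5-oxooxolane-2-carboxylate
Conditions: tBuOCH(NMe2)2, DME, 75 °C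
Reagents that add atoms: tert-butoxybis(dimethylamino)methane CN(C)C(OC(C)(C)C)N(C)C
Why: Condensation with Bredereck's reagent occurs only at the lactone α-CH2, because the tertiary C2–H cannot form an enaminone.

Step 16
Reactants: 24 benzyl (2S,4E)-4-[(dimethylamino)methylidene]-5-oxooxolane-2-carboxylate
Product: 26 (2S,4S)-4-methyl-5-oxooxolane-2-carboxylic acid, via methylidene lactone acid 25 (not isolated)
Conditions: H2 (3 bar), Pd/C, iPrOH, rt
Reagents that add atoms: none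
Why: Hydrogenation with loss of dimethylamine gives the exocyclic methylene lactone, which takes up hydrogen on the face opposite the C2 carboxyl to give the cis methyl lactone (future C20, S), and the benzyl ester is hydrogenolysed in the same operation.

Step 17
Reactants: 26 (2S,4S)-4-methyl-5-oxooxolane-2-carboxylic acid
Product: 27 S-(pyridin-2-yl) (2S,4S)-4-methyl-5-oxooxolane-2-carbothioate
Conditions: 2,2'-dipyridyl disulfide, PPh3, CH2Cl2, rt
Reagents that add atoms: 2,2'-dipyridyl disulfide c1ccc(SSc2ccccn2)nc1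
Why: Redox condensation (Mukaiyama thioesterification) gives an acyl donor that does not acylate alcohols without activation.

Step 18
Reactants: 21 tert-butyl (2R,3S,3aR,3'R,4S,4'R,8aR)-3-ethyl-3'-hydroxy-4-(2-iodoethyl)-4'-methyl-5'-oxooctahydrospiro[furo[3,2-c]azepine-2,2'-oxolane]-5-carboxylate; 27 S-(pyridin-2-yl) (2S,4S)-4-methyl-5-oxooxolane-2-carbothioate
Product: 28 tert-butyl (2R,3S,3aR,3'R,4S,4'R,8aR)-3-ethyl-3'-hydroxy-4'-methyl-4-{3-[(2S,4S)-4-methyl-5-oxooxolan-2-yl]-3-oxopropyl}-5'-oxooctahydrospiro[furo[3,2-c]azepine-2,2'-oxolane]-5-carboxylate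
Conditions: NiCl2(dme) (10 mol %), 4,4'-di-tert-butyl-2,2'-bipyridine (10 mol %), Zn (2 equiv), DMA, rt
Reagents that add atoms: none
Why: Nickel-catalysed reductive cross-electrophile acylation joins the primary iodide and the thioester (C2–C3 bond) without a preformed organometallic, so the free hydroxyl, carbamate and both lactones are tolerated and no stereocentre is touched.

Step 19
Reactants: 28 tert-butyl (2R,3S,3aR,3'R,4S,4'R,8aR)-3-ethyl-3'-hydroxy-4'-methyl-4-{3-[(2S,4S)-4-methyl-5-oxooxolan-2-yl]-3-oxopropyl}-5'-oxooctahydrospiro[furo[3,2-c]azepine-2,2'-oxolane]-5-carboxylate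
Product: 30 (1S,2R,3'R,3aR,4'R,10aS,10bR)-1-ethyl-3'-hydroxy-4'-methyl-8-[(2S,4S)-4-methyl-5-oxooxolan-2-yl]-1,3a,4,5,6,10,10a,10b-octahydrospiro[furo[3,2-c]pyrrolo[1,2-a]azepine-2,2'-oxolan]-5'-one (CNP0272443.1), via amino ketone 29 (not isolated)
Conditions: TFA, CH2Cl2, 0 °C; then aq. NaHCO3, rt (argon)
Reagents that add atoms: none
Why: Acidolysis of the Boc group frees the azepane N–H, which condenses with the 1,4-related ketone (cyclodehydration via the iminium) to the endocyclic enamine on neutralisation; the double bond forms toward C2, so C18 is retained.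

**Compound list**

1 | DL-alanine methyl ester hydrochloride | COC(=O)C(C)N.Cl | starting material
2 | methyl N-(4-bromobutanoyl)-DL-alaninate | COC(=O)C(C)NC(=O)CCCBr | intermediate
3 | 2-(3-bromopropyl)-5-methoxy-4-methyl-1,3-oxazole | COc1oc(CCCBr)nc1C | intermediate
4 | tert-butyl N-[(3S)-2-oxooxolan-3-yl]carbamate (N-Boc-L-homoserine lactone) | O=C1OCC[C@@H]1NC(=O)OC(C)(C)C | starting material
5 | tert-butyl N-[(3S)-2-hydroxyoxolan-3-yl]carbamate (lactol; both anomers) | OC1OCC[C@@H]1NC(=O)OC(C)(C)C | intermediate (not isolated)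
6 | tert-butyl N-[(3S)-5-hydroxypent-1-yn-3-yl]carbamate | C#C[C@H](CCO)NC(=O)OC(C)(C)C | intermediate
7 | tert-butyl N-[(3S)-5-(benzyloxy)pent-1-yn-3-yl]carbamate | C#C[C@H](CCOCc1ccccc1)NC(=O)OC(C)(C)C | intermediate
8 | tert-butyl N-[(3S)-5-(benzyloxy)pent-1-yn-3-yl]-N-[3-(5-methoxy-4-methyl-1,3-oxazol-2-yl)propyl]carbamate | C#C[C@H](CCOCc1ccccc1)N(CCCc1nc(C)c(OC)o1)C(=O)OC(C)(C)C | intermediate
9 | tert-butyl N-[(3S)-1-(benzyloxy)hept-4-yn-3-yl]-N-[3-(5-methoxy-4-methyl-1,3-oxazol-2-yl)propyl]carbamate | CCC#C[C@H](CCOCc1ccccc1)N(CCCc1nc(C)c(OC)o1)C(=O)OC(C)(C)C | intermediate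
10 | oxygen-bridged [4+2] adduct of 9 (7-oxa-2-azabicyclo[2.2.1]hepta-2,5-diene fused to the N-Boc azepane; 9aS; bridgehead epimers) | CCC1=C2[C@H](CCOCc3ccccc3)N(C(=O)OC(C)(C)C)CCCC24OC1(OC)C(C)=N4 | intermediate (not isolated)
11 | tert-butyl (4S)-4-[2-(benzyloxy)ethyl]-3-ethyl-2-methoxy-4,6,7,8-tetrahydro-5H-furo[3,2-c]azepine-5-carboxylate | CCc1c(OC)oc2CCCN(C(=O)OC(C)(C)C)[C@@H](CCOCc3ccccc3)c12 | intermediate (not isolated)
12 | tert-butyl (4S,8aR)-4-[2-(benzyloxy)ethyl]-3-ethyl-2-oxo-2,4,6,7,8,8a-hexahydro-5H-furo[3,2-c]azepine-5-carboxylate | CCC1=C2[C@@H](CCCN(C(=O)OC(C)(C)C)[C@H]2CCOCc3ccccc3)OC1=O | intermediate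
13 | tert-butyl (3S,3aR,4S,8aR)-4-[2-(benzyloxy)ethyl]-3-ethyl-2-oxooctahydro-5H-furo[3,2-c]azepine-5-carboxylate | CC[C@H]1[C@H]2[C@@H](CCCN(C(=O)OC(C)(C)C)[C@H]2CCOCc3ccccc3)OC1=O | intermediate
14 | methyl prop-2-ynoate | C#CC(=O)OC | starting material
15 | methyl (2E)-3-(benzyloxy)prop-2-enoate | COC(=O)/C=C/OCc1ccccc1 | intermediate
16 | methyl (2E)-3-(benzyloxy)-3-[(2S,3S,3aR,4S,8aR)-4-[2-(benzyloxy)ethyl]-5-(tert-butoxycarbonyl)-3-ethyl-2-hydroxyoctahydro-2H-furo[3,2-c]azepin-2-yl]prop-2-enoate | CC[C@H]1[C@H]2[C@@H](CCCN(C(=O)OC(C)(C)C)[C@H]2CCOCc3ccccc3)O[C@]1(O)/C(OCc4ccccc4)=C\C(=O)OC | intermediate (not isolated)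
17 | tert-butyl (2R,3S,3aR,4S,8aR)-3'-(benzyloxy)-4-[2-(benzyloxy)ethyl]-3-ethyl-5'-oxooctahydro-5'H-spiro[furo[3,2-c]azepine-2,2'-furan]-5-carboxylate | CC[C@H]1[C@H]2[C@@H](CCCN(C(=O)OC(C)(C)C)[C@H]2CCOCc3ccccc3)O[C@@]14OC(=O)C=C4OCc5ccccc5 | intermediate
18 | tert-butyl (2R,3S,3aR,4S,8aR)-3-ethyl-3'-hydroxy-4-(2-hydroxyethyl)-5'-oxooctahydro-5'H-spiro[furo[3,2-c]azepine-2,2'-furan]-5-carboxylate (tetronic acid, enol form) | CC[C@H]1[C@H]2[C@@H](CCCN(C(=O)OC(C)(C)C)[C@H]2CCO)O[C@@]13OC(=O)C=C3O | intermediate (not isolated)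
19 | tert-butyl (2R,3S,3aR,3'R,4S,8aR)-3-ethyl-3'-hydroxy-4-(2-hydroxyethyl)-5'-oxooctahydrospiro[furo[3,2-c]azepine-2,2'-oxolane]-5-carboxylate | CC[C@H]1[C@H]2[C@@H](CCCN(C(=O)OC(C)(C)C)[C@H]2CCO)O[C@@]13OC(=O)C[C@H]3O | intermediate
20 | tert-butyl (2R,3S,3aR,3'R,4S,4'R,8aR)-3-ethyl-3'-hydroxy-4-(2-hydroxyethyl)-4'-methyl-5'-oxooctahydrospiro[furo[3,2-c]azepine-2,2'-oxolane]-5-carboxylate | CC[C@H]1[C@H]2[C@@H](CCCN(C(=O)OC(C)(C)C)[C@H]2CCO)O[C@@]13OC(=O)[C@H](C)[C@H]3O | intermediate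
21 | tert-butyl (2R,3S,3aR,3'R,4S,4'R,8aR)-3-ethyl-3'-hydroxy-4-(2-iodoethyl)-4'-methyl-5'-oxooctahydrospiro[furo[3,2-c]azepine-2,2'-oxolane]-5-carboxylate | CC[C@H]1[C@H]2[C@@H](CCCN(C(=O)OC(C)(C)C)[C@H]2CCI)O[C@@]13OC(=O)[C@H](C)[C@H]3O | intermediate
22 | (2S)-5-oxooxolane-2-carboxylic acid | OC(=O)[C@@H]1CCC(=O)O1 | starting material
23 | benzyl (2S)-5-oxooxolane-2-carboxylate | O=C(OCc1ccccc1)[C@@H]1CCC(=O)O1 | intermediate
24 | benzyl (2S,4E)-4-[(dimethylamino)methylidene]-5-oxooxolane-2-carboxylate | O=C(OCc1ccccc1)[C@@H]1C/C(=C\N(C)C)C(=O)O1 | intermediate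
25 | (2S)-4-methylidene-5-oxooxolane-2-carboxylic acid | OC(=O)[C@@H]1CC(=C)C(=O)O1 | intermediate (not isolated)
26 | (2S,4S)-4-methyl-5-oxooxolane-2-carboxylic acid | OC(=O)[C@@H]1C[C@H](C)C(=O)O1 | intermediate
27 | S-(pyridin-2-yl) (2S,4S)-4-methyl-5-oxooxolane-2-carbothioate | O=C(Sc1ccccn1)[C@@H]1C[C@H](C)C(=O)O1 | intermediate
28 | tert-butyl (2R,3S,3aR,3'R,4S,4'R,8aR)-3-ethyl-3'-hydroxy-4'-methyl-4-{3-[(2S,4S)-4-methyl-5-oxooxolan-2-yl]-3-oxopropyl}-5'-oxooctahydrospiro[furo[3,2-c]azepine-2,2'-oxolane]-5-carboxylate | CC[C@H]1[C@H]2[C@@H](CCCN(C(=O)OC(C)(C)C)[C@H]2CCC(=O)[C@@H]3C[C@H](C)C(=O)O3)O[C@@]14OC(=O)[C@H](C)[C@H]4O | intermediate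
29 | (2R,3S,3aR,3'R,4S,4'R,8aR)-3-ethyl-3'-hydroxy-4'-methyl-4-{3-[(2S,4S)-4-methyl-5-oxooxolan-2-yl]-3-oxopropyl}octahydrospiro[furo[3,2-c]azepine-2,2'-oxolan]-5'-one (amino ketone) | CC[C@H]1[C@H]2[C@@H](CCCN[C@H]2CCC(=O)[C@@H]3C[C@H](C)C(=O)O3)O[C@@]14OC(=O)[C@H](C)[C@H]4O | intermediate (not isolated)
30 | (1S,2R,3'R,3aR,4'R,10aS,10bR)-1-ethyl-3'-hydroxy-4'-methyl-8-[(2S,4S)-4-methyl-5-oxooxolan-2-yl]-1,3a,4,5,6,10,10a,10b-octahydrospiro[furo[3,2-c]pyrrolo[1,2-a]azepine-2,2'-oxolan]-5'-one (CNP0272443.1) | CC[C@H]1[C@H]2[C@@H](CCCN3C([C@@H]4C[C@H](C)C(=O)O4)=CC[C@@H]23)O[C@@]12OC(=O)[C@H](C)[C@H]2O | target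

**Step count**

Total step count: 19 (12 in the main line, 2 for oxazole 3, 1 for acrylate 15, 4 for thioester 27).
Longest linear sequence: 12 steps, from 4 to 30 (steps 3–8, 10–13, 18, 19).

**Steps most likely to fail, with fallbacks**

Step 7. The alkyne is unactivated and the tether is a flexible carbamate, so the thermal [4+2] may be slow, and the C8 configuration depends on equilibration of the butenolide. The fallback sets out from 7 and comes back at 12. N-alkylation of 7 with 2-(3-bromopropyl)-1,3-dioxolane (NaH, DMF) gives tert-butyl N-[(3S)-5-(benzyloxy)pent-1-yn-3-yl]-N-[3-(1,3-dioxolan-2-yl)propyl]carbamate F1. Acetylide ethylation (n-BuLi, EtI, DMPU) gives tert-butyl N-[(3S)-1-(benzyloxy)hept-4-yn-3-yl]-N-[3-(1,3-dioxolan-2-yl)propyl]carbamate F2. PPTS in wet acetone unmasks tert-butyl N-[(3S)-1-(benzyloxy)hept-4-yn-3-yl]-N-(4-oxobutyl)carbamate F3. A Ru3(CO)12-catalysed cyclocarbonylation of the ynal (CO 10 bar, toluene, 160 °C; hetero-Pauson–Khand [2+2+1] of alkyne, aldehyde and CO) then closes azepane and butenolide in one step to 12; closure of a seven-membered ring this way is itself unproven.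

Step 10. The lithio acrylate is a strong base and 13 has an α-proton, so enolisation or reagent decomposition can compete with addition to a hindered lactone. The fallback sets out from 13 and comes back at 17. The lithium acetylide of 14 (LiN(SiMe3)2, THF, −78 °C) adds to the lactone to give methyl 3-[(2S,3S,3aR,4S,8aR)-4-[2-(benzyloxy)ethyl]-5-(tert-butoxycarbonyl)-3-ethyl-2-hydroxyoctahydro-2H-furo[3,2-c]azepin-2-yl]prop-2-ynoate F4. PBu3-catalysed conjugate addition of benzyl alcohol to the ynoate, followed by DBU-promoted lactonisation of the hemiketal hydroxyl onto the ester, then builds the tetronate ring stepwise and gives 17.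

Step 18. The cross-electrophile acylation must outcompete reduction or homocoupling of the iodide in the presence of a free hydroxyl. The fallback sets out from 21 and comes back at 30. Silylation (Et3SiCl, imidazole, DMAP, DMF) gives tert-butyl (2R,3S,3aR,3'R,4S,4'R,8aR)-3-ethyl-4-(2-iodoethyl)-4'-methyl-5'-oxo-3'-[(triethylsilyl)oxy]octahydrospiro[furo[3,2-c]azepine-2,2'-oxolane]-5-carboxylate F5. Zinc insertion (Zn dust, DMA) gives the alkylzinc iodide, which is acylated by 27 under PdCl2(PPh3)2 catalysis (thioester–organozinc ketone synthesis) to tert-butyl (2R,3S,3aR,3'R,4S,4'R,8aR)-3-ethyl-4'-methyl-4-{3-[(2S,4S)-4-methyl-5-oxooxolan-2-yl]-3-oxopropyl}-5'-oxo-3'-[(triethylsilyl)oxy]octahydrospiro[furo[3,2-c]azepine-2,2'-oxolane]-5-carboxylate F6. TFA in wet CH2Cl2 then removes the silyl ether and the Boc group and triggers the cyclodehydration to 30.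

Further compounds
F1 | step 7 | tert-butyl N-[(3S)-5-(benzyloxy)pent-1-yn-3-yl]-N-[3-(1,3-dioxolan-2-yl)propyl]carbamate | C#C[C@H](CCOCc1ccccc1)N(CCCC1OCCO1)C(=O)OC(C)(C)C
F2 | step 7 | tert-butyl N-[(3S)-1-(benzyloxy)hept-4-yn-3-yl]-N-[3-(1,3-dioxolan-2-yl)propyl]carbamate | CCC#C[C@H](CCOCc1ccccc1)N(CCCC1OCCO1)C(=O)OC(C)(C)C
F3 | step 7 | tert-butyl N-[(3S)-1-(benzyloxy)hept-4-yn-3-yl]-N-(4-oxobutyl)carbamate | CCC#C[C@H](CCOCc1ccccc1)N(CCCC=O)C(=O)OC(C)(C)C
F4 | step 10 | methyl 3-[(2S,3S,3aR,4S,8aR)-4-[2-(benzyloxy)ethyl]-5-(tert-butoxycarbonyl)-3-ethyl-2-hydroxyoctahydro-2H-furo[3,2-c]azepin-2-yl]prop-2-ynoate | CC[C@H]1[C@H]2[C@@H](CCCN(C(=O)OC(C)(C)C)[C@H]2CCOCc3ccccc3)O[C@]1(O)C#CC(=O)OC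
F5 | step 18 | tert-butyl (2R,3S,3aR,3'R,4S,4'R,8aR)-3-ethyl-4-(2-iodoethyl)-4'-methyl-5'-oxo-3'-[(triethylsilyl)oxy]octahydrospiro[furo[3,2-c]azepine-2,2'-oxolane]-5-carboxylate | CC[C@H]1[C@H]2[C@@H](CCCN(C(=O)OC(C)(C)C)[C@H]2CCI)O[C@@]13OC(=O)[C@H](C)[C@H]3O[Si](CC)(CC)CC
F6 | step 18 | tert-butyl (2R,3S,3aR,3'R,4S,4'R,8aR)-3-ethyl-4'-methyl-4-{3-[(2S,4S)-4-methyl-5-oxooxolan-2-yl]-3-oxopropyl}-5'-oxo-3'-[(triethylsilyl)oxy]octahydrospiro[furo[3,2-c]azepine-2,2'-oxolane]-5-carboxylate | CC[C@H]1[C@H]2[C@@H](CCCN(C(=O)OC(C)(C)C)[C@H]2CCC(=O)[C@@H]3C[C@H](C)C(=O)O3)O[C@@]14OC(=O)[C@H](C)[C@H]4O[Si](CC)(CC)CC
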